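**Retrosynthetic overview** (labdane numbering)
1. Endgame: the target comes from acetylation and saponification of a 2β-hydroxy ethyl ester. The C-8(17) methylene comes from reductive 1,3-transposition of a C-7=C-8–C-17H2OH allylic alcohol. C-12–C-13 comes from a B-alkyl Suzuki coupling of a C-9 vinyl group with a (Z)-3-iodobut-2-enoate. The axial 2β-OH comes from α-face hydride attack on a C-2 ketone.
2. Key disconnection: both decalin rings close from one acyclic chain in one operation. C-5–C-10 forms by radical conjugate addition, then C-7–C-8 forms by intramolecular olefination, so this bond is first made as C=C.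
3. Enabling feature: ring-fusion carbon C-10 is quaternary and bears a methyl group, so it is a latent tertiary radical from a C-10=CH2 alkene plus a hydrogen atom. C-5 of ring A lies β to C-7 of ring B, so C-5–C-7 is a latent enal. The C-8=C-17 methylene next to the C-7 methylene of ring B is the transposed form of a ring-B cyclohexenecarboxylate, so C-8 is a latent phosphonoacetate carbon.
4. Chain assembly: cross-metathesis, asymmetric 2-bromoallylation (C-2, used as a temporary 2α relay stereocentre), Stille coupling, and iridium-catalysed allylic alkylation (C-9).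
5. Ring order: ring A, then ring B, both in step 9.

Key step: step 9

Assumption: the six building blocks marked as starting materials in the compound list are taken as commercial, and the phosphonate-bearing carbon is carried as an epimer mixture because it becomes sp2 in the key step.

Step 1
Reactants: 1 methyl 3,3-dimethylpent-4-enoate; 2 allyl tert-butyldimethylsilyl ether
Product: 3 methyl (E)-6-(tert-butyldimethylsilyloxy)-3,3-dimethylhex-4-enoate
Conditions: second-generation Hoveyda–Grubbs catalyst (3 mol%), 2 (3 equiv), CH2Cl2, 40 °C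
Reagents that add atoms: none
Why: Olefin cross-metathesis between a vinyl group on a quaternary carbon, which does not homodimerise, and an excess of an unhindered allyl ether should give the crossed alkene, and the bulk of the quaternary carbon should enforce the E geometry.

Step 2
Reactants: 3 methyl (E)-6-(tert-butyldimethylsilyloxy)-3,3-dimethylhex-4-enoate
Product: 4 (E)-6-(tert-butyldimethylsilyloxy)-3,3-dimethylhex-4-enal
Conditions: i-Bu2AlH (1.1 equiv), CH2Cl2, −78 °C; aq. Rochelle salt
Reagents that add atoms: none
Why: Partial ester reduction with i-Bu2AlH stops at the aluminium hemiacetal at low temperature and releases the aldehyde on work-up; no stereocentre is formed.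

Step 3
Reactants: 4 (E)-6-(tert-butyldimethylsilyloxy)-3,3-dimethylhex-4-enal; 5 2,3-dibromopropene
Product: 6 (4S,7E)-2-bromo-9-(tert-butyldimethylsilyloxy)-6,6-dimethyl-4-(triethylsilyloxy)nona-1,7-diene
Conditions: CrCl2 (10 mol%), chiral oxazoline–sulfonamide ligand (12 mol%), Co(phthalocyanine) (1 mol%), Mn, Et3SiCl, THF, rt
Reagents that add atoms: chlorotriethylsilane CC[Si](Cl)(CC)CC
Why: In this catalytic asymmetric Nozaki–Hiyama-type 2-haloallylation only the allylic C–Br bond is reduced to an allylchromium species, the ligand enantiomer is chosen so that addition to one aldehyde face sets the (S) carbinol (C-2), and Et3SiCl frees the chromium while capping the alkoxide as its silyl ether.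

Step 4
Reactants: 6 (4S,7E)-2-bromo-9-(tert-butyldimethylsilyloxy)-6,6-dimethyl-4-(triethylsilyloxy)nona-1,7-diene; 7 (E)-3-(tributylstannyl)prop-2-en-1-ol
Product: 8 (2E,6S,9E)-11-(tert-butyldimethylsilyloxy)-8,8-dimethyl-4-methylidene-6-(triethylsilyloxy)undeca-2,9-dien-1-ol
Conditions: Pd(PPh3)4 (5 mol%), CuI (10 mol%), DMF, 50 °C
Reagents that add atoms: none
Why: Stille coupling of a 2-bromo-1-alkene with an (E)-alkenylstannane proceeds with retention of alkene geometry and gives the 2-substituted (E)-dienol; no stereocentre is touched.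

Step 5
Reactants: 8 (2E,6S,9E)-11-(tert-butyldimethylsilyloxy)-8,8-dimethyl-4-methylidene-6-(triethylsilyloxy)undeca-2,9-dien-1-ol
Product: 9 methyl carbonate of dienol 8
Conditions: ClCO2Me, pyridine, CH2Cl2, 0 °C
Reagents that add atoms: methyl chloroformate COC(=O)Cl
Why: O-acylation of the only free primary alcohol gives the allylic carbonate that serves as leaving group and latent base in the next step.

Step 6
Reactants: 9 methyl carbonate of dienol 8; 10 triethyl phosphonoacetate
Product: 11 ethyl (3R,6S,9E)-11-(tert-butyldimethylsilyloxy)-2-(diethoxyphosphoryl)-3-ethenyl-8,8-dimethyl-4-methylidene-6-(triethylsilyloxy)undec-9-enoate (epimers at C-2 of the chain)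
Conditions: [Ir(cod)Cl]2 (2 mol%), BINOL-derived bis(1-phenylethyl)amine phosphoramidite (4 mol%), TBD (8 mol%), 10 (1.5 equiv), THF, 50 °C
Reagents that add atoms: none
Why: Iridium-catalysed asymmetric allylic alkylation of a dienyl carbonate with a stabilised carbanion is branched-selective, the methoxide released from the carbonate acts as the base, and the ligand enantiomer is chosen to set the (R) centre that becomes C-9 and carries the new vinyl group.

Step 7
Reactants: 11 silyl-protected phosphonoacetate
Product: 12 ethyl (3R,6S,9E)-2-(diethoxyphosphoryl)-3-ethenyl-6,11-dihydroxy-8,8-dimethyl-4-methylideneundec-9-enoate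
Conditions: HF·pyridine, THF, 0 °C to rt
Reagents that add atoms: none
Why: Fluoride-driven desilylation removes both silyl ethers under non-basic conditions that leave the phosphonoacetate and the skipped diene untouched.

Step 8
Reactants: 12 diol
Product: 13 ethyl (3R,6S,9E)-2-(diethoxyphosphoryl)-3-ethenyl-6-hydroxy-8,8-dimethyl-4-methylidene-11-oxoundec-9-enoate
Conditions: activated MnO2, CH2Cl2, rt
Reagents that add atoms: none
Why: MnO2 oxidises only the allylic alcohol, so the (E)-enal is unveiled under neutral conditions next to the base-sensitive phosphonoacetate while the C-2 carbinol stays free.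

Step 9
Reactants: 13 acyclic enal phosphonoacetate
Product: 15 ethyl 2α-hydroxy-13,14,15,16-tetranorlabda-7,11-dien-17-oate (5α-H; 9α-H; 10β-CH3), via ring-A aldehyde 14 (not isolated)
Conditions: Fe(acac)3 (30 mol%), PhSiH3 (2.5 equiv), Na2HPO4 (2 equiv), EtOH/THF 1:1 (0.01 M), 60 °C
Reagents that add atoms: none
Why: Proposed new method: an iron hydride formed from Fe(acac)3 and PhSiH3 transfers a hydrogen atom to the CH2 terminus of the 1,1-disubstituted alkene (this makes the C-20 methyl group and a tertiary C-10 radical), the radical adds 6-exo-trig to C-5 of the enal to close ring A, divalent iron reduces the α-formyl radical to an enolate, and the base equivalent stored in that enolate (directly or through ethoxide) deprotonates the far more acidic phosphonoacetate C-8–H, so that aldehyde 14 and its own phosphonate carbanion appear together and close ring B by intramolecular Horner–Wadsworth–Emmons olefination (6-exo-trig addition of C-8 to the C-7 aldehyde, then syn-elimination of diethyl phosphate). The closest known reaction types are the iron-catalysed reductive olefin coupling (hydrogen-atom-transfer Giese reaction) and the radical–polar crossover annulations in which the same kind of enolate is intercepted by an aldol reaction; the new element is the relay of the enolate basicity to an olefination. C-10 and C-5 are set in a chair-like transition state in which the C-2 hydroxyl, the C-9 branch and the enal arm are equatorial and only the small new methyl group is axial beside the axial C-4 methyl group, which should give 10β-CH3 and 5α-H, while C-9 is carried through unchanged and C-8 loses its stereocentre. The step needs hydrogen-atom transfer to the 1,1-disubstituted alkene rather than to the vinyl group or the electron-poor enal, which the usual reactivity order of such iron hydrides secures, and it needs ring closure to outrun intermolecular olefination of 13, which high dilution, the absence of any free strong base (Na2HPO4 only scavenges the diethyl phosphate) and the high effective molarity of the trans-diequatorial arms of 14 secure.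

Step 10
Reactants: 15 ethyl 2α-hydroxy-13,14,15,16-tetranorlabda-7,11-dien-17-oate
Product: 16 ethyl 2-oxo-13,14,15,16-tetranorlabda-7,11-dien-17-oate
Conditions: Dess–Martin periodinane, CH2Cl2, rt
Reagents that add atoms: none
Why: Mild hypervalent-iodine oxidation removes the 2α relay stereocentre, whose job is done, without touching the alkenes or C-9.

Step 11
Reactants: 16 ethyl 2-oxo-13,14,15,16-tetranorlabda-7,11-dien-17-oate
Product: 17 13,14,15,16-tetranorlabda-7,11-diene-2β,17-diol
Conditions: i-Bu2AlH (5 equiv), CH2Cl2, −78 to 0 °C; aq. Rochelle salt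
Reagents that add atoms: none
Why: i-Bu2AlH reduces the conjugated ester in a 1,2 sense to the allylic alcohol and also reduces the ketone; the β face of C-2 is shielded by the two syn-axial methyl groups on C-4 and C-10, so hydride should arrive from the α face and set the axial 2β-OH.

Step 12
Reactants: 18 ethyl but-2-ynoate
Product: 19 ethyl (Z)-3-iodobut-2-enoate
Conditions: NaI, AcOH, 110 °C
Reagents that add atoms: sodium iodide [Na+].[I-]
Why: Conjugate addition of iodide to the ynoate followed by anti protonation (hydroiodination) places iodine cis to the ester and so fixes the later 13Z geometry.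

Step 13
Reactants: 17 13,14,15,16-tetranorlabda-7,11-diene-2β,17-diol; 19 ethyl (Z)-3-iodobut-2-enoate
Product: 21 ethyl (13Z)-2β,17-dihydroxylabda-7,13-dien-15-oate, via B-alkyl borane 20 (not isolated)
Conditions: 9-BBN-H (3.5 equiv), THF, rt to 50 °C; then 19, Pd(dppf)Cl2 (5 mol%), AsPh3 (5 mol%), Cs2CO3, DMF/H2O, rt
Reagents that add atoms: none
Why: 9-BBN-H hydroborates the monosubstituted vinyl group at its terminus and leaves the trisubstituted ring alkene alone, and the B-alkyl Suzuki–Miyaura coupling then forms C-12–C-13 with retention of the iodoalkene geometry.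

Step 14
Reactants: 21 ethyl (13Z)-2β,17-dihydroxylabda-7,13-dien-15-oate
Product: 24 ethyl (13Z)-2β-hydroxylabda-8(17),13-dien-15-oate, via allylic sulfonylhydrazine 22 (not isolated), via allylic diazene 23 (not isolated)
Conditions: 2-nitrobenzenesulfonylhydrazide, PPh3, diethyl azodicarboxylate, THF, −30 °C to rt
Reagents that add atoms: none
Why: Mitsunobu displacement takes place only at the primary allylic alcohol because the axial 2β-OH is too hindered; loss of sulfinic acid then gives an allylic diazene whose retro-ene loss of N2 delivers hydrogen to C-7 and moves the alkene to C-8(17) (reductive 1,3-transposition of an allylic alcohol).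

Step 15
Reactants: 24 ethyl (13Z)-2β-hydroxylabda-8(17),13-dien-15-oate
Product: 25 (13Z)-2β-hydroxylabda-8(17),13-dien-15-oic acid
Conditions: LiOH, THF/MeOH/H2O, 40 °C; then 1 M HCl
Reagents that add atoms: lithium hydroxide [Li+].[OH-]
Why: Saponification is done before the acetate is installed, so no ester selectivity is needed and the Z-enoate geometry is not disturbed.

Step 16
Reactants: 25 (13Z)-2β-hydroxylabda-8(17),13-dien-15-oic acid
Product: 26 (13Z)-2β-acetoxylabda-8(17),13-dien-15-oic acid (target)
Conditions: Ac2O, DMAP (cat.), pyridine, 40 °C; aq. work-up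
Reagents that add atoms: acetic anhydride CC(=O)OC(C)=O
Why: DMAP-catalysed acetylation esterifies the hindered axial alcohol with retention at C-2, and any mixed anhydride formed at the acid is hydrolysed on aqueous work-up.

**Compound list**
1 | methyl 3,3-dimethylpent-4-enoate | C=CC(C)(C)CC(=O)OC | starting material
2 | allyl tert-butyldimethylsilyl ether | C=CCO[Si](C)(C)C(C)(C)C | starting material
3 | methyl (E)-6-(tert-butyldimethylsilyloxy)-3,3-dimethylhex-4-enoate | COC(=O)CC(C)(C)/C=C/CO[Si](C)(C)C(C)(C)C | intermediate
4 | (E)-6-(tert-butyldimethylsilyloxy)-3,3-dimethylhex-4-enal | O=CCC(C)(C)/C=C/CO[Si](C)(C)C(C)(C)C | intermediate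
5 | 2,3-dibromopropene | C=C(Br)CBr | starting material
6 | (4S,7E)-2-bromo-9-(tert-butyldimethylsilyloxy)-6,6-dimethyl-4-(triethylsilyloxy)nona-1,7-diene | CC(C)(C)[Si](C)(C)OC/C=C/C(C)(C)C[C@H](O[Si](CC)(CC)CC)CC(Br)=C | intermediate
7 | (E)-3-(tributylstannyl)prop-2-en-1-ol | CCCC[Sn](CCCC)(CCCC)/C=C/CO | starting material
8 | (2E,6S,9E)-11-(tert-butyldimethylsilyloxy)-8,8-dimethyl-4-methylidene-6-(triethylsilyloxy)undeca-2,9-dien-1-ol | CC(C)(C)[Si](C)(C)OC/C=C/C(C)(C)C[C@H](O[Si](CC)(CC)CC)CC(=C)/C=C/CO | intermediate
9 | methyl carbonate of dienol 8 | CC(C)(C)[Si](C)(C)OC/C=C/C(C)(C)C[C@H](O[Si](CC)(CC)CC)CC(=C)/C=C/COC(=O)OC | intermediate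
10 | triethyl phosphonoacetate | CCOC(=O)CP(=O)(OCC)OCC | starting material
11 | ethyl (3R,6S,9E)-11-(tert-butyldimethylsilyloxy)-2-(diethoxyphosphoryl)-3-ethenyl-8,8-dimethyl-4-methylidene-6-(triethylsilyloxy)undec-9-enoate | CC(C)(C)[Si](C)(C)OC/C=C/C(C)(C)C[C@H](O[Si](CC)(CC)CC)CC(=C)[C@@H](C=C)C(P(=O)(OCC)OCC)C(=O)OCC | intermediate
12 | ethyl (3R,6S,9E)-2-(diethoxyphosphoryl)-3-ethenyl-6,11-dihydroxy-8,8-dimethyl-4-methylideneundec-9-enoate | OC/C=C/C(C)(C)C[C@H](O)CC(=C)[C@@H](C=C)C(P(=O)(OCC)OCC)C(=O)OCC | intermediate
13 | ethyl (3R,6S,9E)-2-(diethoxyphosphoryl)-3-ethenyl-6-hydroxy-8,8-dimethyl-4-methylidene-11-oxoundec-9-enoate | O=C/C=C/C(C)(C)C[C@H](O)CC(=C)[C@@H](C=C)C(P(=O)(OCC)OCC)C(=O)OCC | intermediate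
14 | ring-A aldehyde: cyclohexane with equatorial CH2CHO at C-5, 10β-CH3, 2α-OH and the C-9 vinyl/phosphonoacetate branch on C-10 | O=CC[C@H]1C(C)(C)C[C@H](O)C[C@]1(C)[C@@H](C=C)C(P(=O)(OCC)OCC)C(=O)OCC | intermediate
15 | ethyl 2α-hydroxy-13,14,15,16-tetranorlabda-7,11-dien-17-oate | CCOC(=O)C1=CC[C@H]2C(C)(C)C[C@H](O)C[C@]2(C)[C@H]1C=C | intermediate
16 | ethyl 2-oxo-13,14,15,16-tetranorlabda-7,11-dien-17-oate | CCOC(=O)C1=CC[C@H]2C(C)(C)CC(=O)C[C@]2(C)[C@H]1C=C | intermediate
17 | 13,14,15,16-tetranorlabda-7,11-diene-2β,17-diol | OCC1=CC[C@H]2C(C)(C)C[C@@H](O)C[C@]2(C)[C@H]1C=C | intermediate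
18 | ethyl but-2-ynoate | CC#CC(=O)OCC | starting material
19 | ethyl (Z)-3-iodobut-2-enoate | C/C(I)=C/C(=O)OCC | intermediate
20 | tris(9-BBN) adduct of 17: B-alkyl borane at C-12, borinic esters at both oxygens | C(OB1C2CCCC1CCC2)C3=CC[C@H]4C(C)(C)C[C@@H](OB5C6CCCC5CCC6)C[C@]4(C)[C@H]3CCB7C8CCCC7CCC8 | intermediate
21 | ethyl (13Z)-2β,17-dihydroxylabda-7,13-dien-15-oate | OCC1=CC[C@H]2C(C)(C)C[C@@H](O)C[C@]2(C)[C@H]1CC/C(C)=C\C(=O)OCC | intermediate
22 | N-(C-17 allyl)-N-(2-nitrobenzenesulfonyl)hydrazine of 21 | NN(CC1=CC[C@H]2C(C)(C)C[C@@H](O)C[C@]2(C)[C@H]1CC/C(C)=C\C(=O)OCC)S(=O)(=O)c1ccccc1[N+](=O)[O-] | intermediate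
23 | C-17 allylic diazene | N=NCC1=CC[C@H]2C(C)(C)C[C@@H](O)C[C@]2(C)[C@H]1CC/C(C)=C\C(=O)OCC | intermediate
24 | ethyl (13Z)-2β-hydroxylabda-8(17),13-dien-15-oate | C=C1CC[C@H]2C(C)(C)C[C@@H](O)C[C@]2(C)[C@H]1CC/C(C)=C\C(=O)OCC | intermediate
25 | (13Z)-2β-hydroxylabda-8(17),13-dien-15-oic acid | C=C1CC[C@H]2C(C)(C)C[C@@H](O)C[C@]2(C)[C@H]1CC/C(C)=C\C(=O)O | intermediate
26 | (2R,5S,9S,10S,13Z)-2-acetoxylabda-8(17),13-dien-15-oic acid | C=C1CC[C@H]2C(C)(C)C[C@@H](OC(C)=O)C[C@]2(C)[C@H]1CC/C(C)=C\C(=O)O | target

Total step count: 16. Longest linear sequence: 15 (steps 1–11 and 13–16).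

**Steps most likely to fail**

Step 9. The base equivalent of the enolate may be lost to the silane or the buffer, so that the olefination stalls. Over-long exposure may also lead to hydrogen-atom transfer at the vinyl group. The fallback sets out from 13. The iron-hydride Giese cyclisation is run alone (Fe(acac)3, PhSiH3, EtOH, one equivalent of AcOH as proton source) and ring-A aldehyde 14 is isolated. Ring B is then closed in a separate Horner–Wadsworth–Emmons step (LiCl, DBU, MeCN, high dilution), which returns to the route at 15. Both reactions are known types, and the detour makes no compound outside the list (F0).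

Step 6. Branched regioselectivity or enantiofacial control may erode, because the bulky phosphonoacetate anion has to attack next to a 1,1-disubstituted alkene. The fallback sets out from 9 and moves the phosphorus introduction to after the C–C bond formation.
- The same allylic alkylation with the smaller diethyl malonate gives the branched malonate F1.
- Krapcho dealkoxycarbonylation (LiCl, wet DMSO, heat) gives the branched ethyl ester F2.
- Deprotonation with LDA, trapping with ClP(OEt)2 and oxidation with H2O2 installs the phosphonate and returns to 11.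

Step 1. Metathesis at the vinyl group on the quaternary carbon may be sluggish, while homodimerisation of the allyl ether consumes the catalyst. The fallback sets out from 1.
- Ozonolysis (O3, then Me2S) gives methyl 3,3-dimethyl-4-oxobutanoate F3.
- Wittig reaction with (triphenylphosphoranylidene)acetaldehyde gives methyl (E)-3,3-dimethyl-6-oxohex-4-enoate F4.
- Luche reduction (NaBH4, CeCl3, MeOH) gives methyl (E)-6-hydroxy-3,3-dimethylhex-4-enoate F5.
- Silylation (TBSCl, imidazole) returns to 3.

**Further compounds**
F0 | step 9 | none | none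
F1 | step 6 | branched diethyl malonate adduct of 9 (same spatial arrangement at C-9 as in 11) | CC(C)(C)[Si](C)(C)OC/C=C/C(C)(C)C[C@H](O[Si](CC)(CC)CC)CC(=C)[C@@H](C=C)C(C(=O)OCC)C(=O)OCC
F2 | step 6 | branched ethyl ester after dealkoxycarbonylation | CC(C)(C)[Si](C)(C)OC/C=C/C(C)(C)C[C@H](O[Si](CC)(CC)CC)CC(=C)[C@@H](C=C)CC(=O)OCC
F3 | step 1 | methyl 3,3-dimethyl-4-oxobutanoate | COC(=O)CC(C)(C)C=O
F4 | step 1 | methyl (E)-3,3-dimethyl-6-oxohex-4-enoate | COC(=O)CC(C)(C)/C=C/C=O
F5 | step 1 | methyl (E)-6-hydroxy-3,3-dimethylhex-4-enoate | COC(=O)CC(C)(C)/C=C/CO
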